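**Plan** (cembranoid numbering: lactone ring O–C2–C1–C15(=C17H2)–C16(=O); 14-membered ring C1 to C14; Me18 on C4, C19H2OAc on C8, Me20 on C12)

1. Retrosynthetic cuts, in order: O19–acetyl; C15=C17; ring bond C12–C13; C1–C2 together with lactone bond C16–O; C7=C8; C8–C9.
2. Forward: a C9–C12 iodoalkenyl unit is attached to a phosphonoacetate (C8, C19) and olefinated onto a geraniol-derived C2–C7 aldehyde; the C2 enal is unveiled; the γ-lactone is formed first, the 14-membered carbocycle second, then C17 and the acetate.
3. Enabling feature: the C13–C14 link on lactone carbon C1 is a hydroborated vinyl group, the very group an allylboration leaves on C1 and the only monosubstituted alkene of the seco compound, and C12 is a methyl-bearing sp2 carbon that can carry iodine; boron at C13 and palladium at C12 close the ring.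
4. Helpers: O19 is carried as a silyl ether and C17 is added after ring closure, because an allylic acetate and an acrylate would not survive borane, palladium and amide base.
5. Stereochemistry: C1 and C2 (cis) arise together in a catalyst-controlled anti-allylboration of the enal with an (E)-γ-substituted allylboronate; C3=C4 comes from geraniol, C7=C8 from Still–Gennari olefination, C11=C12 from syn-hydrozirconation; none is touched later.

Key step: step 15

Assumption: (R)-TRIP is taken to deliver the allyl group to the Re face of enal 15, as it does with aryl and alkenyl aldehydes; if the opposite sense is found, the (S) catalyst is used.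
Remark: anions made by deprotonation directly before reaction (alkoxides, enolates, phosphonate anions) and species of catalytic cycles count as activated forms of numbered compounds and carry no number.

**Step 1**
Reactants: 1 pent-3-yn-1-ol
Product: 3 (3E)-4-iodopent-3-en-1-ol, via alkenylzirconocene 2 (not isolated)
Conditions: Cp2Zr(H)Cl (2.5 equiv), THF, rt to 45 °C; I2, 0 °C; 1 M HCl work-up
Reagents that add atoms: iodine, II; Cp2Zr(H)Cl, [H][Zr](Cl)(C1C=CC=C1)C1C=CC=C1 (zirconium stays only in 2)
Why: Hydrozirconation–iodination: syn addition of Zr–H, equilibrated by excess reagent to place zirconium on the less hindered methyl-bearing carbon, then iodinolysis with retention should give the (E)-2-iodo-2-alkene unit (no stereocentre).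

**Step 2**
Reactants: 3 (3E)-4-iodopent-3-en-1-ol
Product: 4 (2E)-2,5-diiodopent-2-ene
Conditions: I2, PPh3, imidazole, CH2Cl2, 0 °C to rt
Reagents that add atoms: iodine, II
Why: Appel-type iodination of the primary alcohol under neutral conditions should leave the alkenyl iodide and its geometry untouched.

**Step 3**
Reactants: 4 (2E)-2,5-diiodopent-2-ene; 5 methyl 2-[bis(2,2,2-trifluoroethoxy)phosphoryl]acetate
Product: 6 methyl (5E)-2-[bis(2,2,2-trifluoroethoxy)phosphoryl]-6-iodohept-5-enoate
Conditions: NaH, DMF, 0 °C; then 4, rt to 45 °C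
Reagents that add atoms: none
Why: SN2 C-alkylation of the stabilised phosphonoacetate anion by the primary iodide should proceed with the alkenyl iodide inert; the new α-stereocentre is racemic and is destroyed in step 6.

**Step 4**
Reactants: 7 geraniol
Product: 8 geranyl 4-methoxybenzyl ether
Conditions: NaH, 4-methoxybenzyl chloride, n-Bu4NI (cat.), THF/DMF, 0 °C to rt
Reagents that add atoms: 4-methoxybenzyl chloride, COc1ccc(CCl)cc1
Why: Williamson etherification of the primary allylic alkoxide gives an ether that should survive the acidic, basic and reducing steps up to step 9.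

**Step 5**
Reactants: 8 geranyl 4-methoxybenzyl ether
Product: 10 (4E)-6-[(4-methoxyphenyl)methoxy]-4-methylhex-4-enal, via epoxide 9 (not isolated)
Conditions: mCPBA (1.05 equiv), CH2Cl2, 0 °C; crude 9, H5IO6, THF/Et2O, 0 °C
Reagents that add atoms: mCPBA, O=C(OO)c1cccc(Cl)c1
Why: Prilezhaev epoxidation should select the remote trisubstituted alkene because the other one is deactivated by the allylic ether oxygen, and periodic acid cleaves the epoxide through its diol (glycol cleavage) to the aldehyde.

**Step 6**
Reactants: 10 (4E)-6-[(4-methoxyphenyl)methoxy]-4-methylhex-4-enal; 6 methyl (5E)-2-[bis(2,2,2-trifluoroethoxy)phosphoryl]-6-iodohept-5-enoate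
Product: 11 methyl (2Z,6E)-2-[(3E)-4-iodopent-3-en-1-yl]-8-[(4-methoxyphenyl)methoxy]-6-methylocta-2,6-dienoate
Conditions: KN(SiMe3)2, 18-crown-6, THF, −78 °C; then 10
Reagents that add atoms: none
Why: Still–Gennari variant of the Horner–Wadsworth–Emmons olefination: fast, irreversible elimination from the electron-poor phosphonate adduct should place the ester cis to the aldehyde-derived chain (C6 cis to C19).

**Step 7**
Reactants: 11 methyl (2Z,6E)-2-[(3E)-4-iodopent-3-en-1-yl]-8-[(4-methoxyphenyl)methoxy]-6-methylocta-2,6-dienoate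
Product: 12 (2Z,6E)-2-[(3E)-4-iodopent-3-en-1-yl]-8-[(4-methoxyphenyl)methoxy]-6-methylocta-2,6-dien-1-ol
Conditions: i-Bu2AlH (2.5 equiv), CH2Cl2, −78 to −20 °C; aq. KNaC4H4O6 work-up
Reagents that add atoms: none
Why: 1,2-Reduction of the conjugated ester by the aluminium hydride at low temperature should give the allylic alcohol without touching the alkenyl iodide or any alkene geometry.

**Step 8**
Reactants: 12 (2Z,6E)-2-[(3E)-4-iodopent-3-en-1-yl]-8-[(4-methoxyphenyl)methoxy]-6-methylocta-2,6-dien-1-ol
Product: 13 tert-butyldimethylsilyl ether of 12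
Conditions: TBSCl, imidazole, CH2Cl2, 0 °C to rt
Reagents that add atoms: tert-butyldimethylsilyl chloride, CC(C)(C)[Si](C)(C)Cl
Why: Silylation of the primary allylic alcohol masks O19 through the borane, palladium and amide-base steps in which an allylic acetate would not survive.

**Step 9**
Reactants: 13 tert-butyldimethylsilyl ether of 12
Product: 14 (2E,6Z,10E)-7-{[tert-butyl(dimethyl)silyl]oxymethyl}-11-iodo-3-methyldodeca-2,6,10-trien-1-ol
Conditions: DDQ, CH2Cl2/pH 7 buffer, 0 °C
Reagents that add atoms: none
Why: Oxidative cleavage of the 4-methoxybenzyl ether (benzylic hydride abstraction by DDQ, hydrolysis of the oxocarbenium ion) is orthogonal to the silyl ether.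

**Step 10**
Reactants: 14 (2E,6Z,10E)-7-{[tert-butyl(dimethyl)silyl]oxymethyl}-11-iodo-3-methyldodeca-2,6,10-trien-1-ol
Product: 15 (2E,6Z,10E)-7-{[tert-butyl(dimethyl)silyl]oxymethyl}-11-iodo-3-methyldodeca-2,6,10-trienal
Conditions: MnO2 (excess), CH2Cl2, rt
Reagents that add atoms: none
Why: Allylic oxidation with MnO2 stops at the enal and should preserve the 2E geometry.

**Step 11**
Reactants: 16 methyl acetate; 17 acrolein
Product: 18 methyl 3-hydroxypent-4-enoate
Conditions: LiN(i-Pr)2, THF, −78 °C; then acrolein; AcOH quench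
Reagents that add atoms: none
Why: Aldol addition of the lithium ester enolate to acrolein occurs 1,2 at −78 °C; the product is racemic, which does not matter because its stereocentre is lost in step 13.

**Step 12**
Reactants: 18 methyl 3-hydroxypent-4-enoate
Product: 19 methyl 3-[(methoxycarbonyl)oxy]pent-4-enoate
Conditions: ClCO2Me, pyridine, DMAP (cat.), CH2Cl2, 0 °C
Reagents that add atoms: methyl chloroformate, COC(=O)Cl
Why: O-Acylation of the secondary allylic alcohol installs the carbonate leaving group needed in step 13.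

**Step 13**
Reactants: 19 methyl 3-[(methoxycarbonyl)oxy]pent-4-enoate
Product: 20 methyl (3E)-5-(4,4,5,5-tetramethyl-1,3,2-dioxaborolan-2-yl)pent-3-enoate
Conditions: CuCl (5 mol %), Xantphos (5 mol %), KOt-Bu (10 mol %), B2pin2 (1.1 equiv), THF, rt
Reagents that add atoms: bis(pinacolato)diboron, CC1(C)OB(OC1(C)C)B1OC(C)(C)C(C)(C)O1
Why: Copper-catalysed γ-selective (SN2') allylic borylation: the boryl–copper species adds to the terminal alkene carbon and anti-elimination of the carbonate should give the linear allylboronate with E geometry.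

**Step 14**
Reactants: 15 (2E,6Z,10E)-7-{[tert-butyl(dimethyl)silyl]oxymethyl}-11-iodo-3-methyldodeca-2,6,10-trienal; 20 methyl (3E)-5-(4,4,5,5-tetramethyl-1,3,2-dioxaborolan-2-yl)pent-3-enoate
Product: 23 (4R,5R)-4-ethenyl-5-[(1E,5Z,9E)-10-iodo-2-methyl-6-{[tert-butyl(dimethyl)silyl]oxymethyl}undeca-1,5,9-trien-1-yl]oxolan-2-one, via O-boryl adduct 21 (not isolated), via hydroxy ester 22 (not isolated)
Conditions: (R)-TRIP (5 mol %), 4 Å molecular sieves, PhMe, −30 °C; H2O quench; crude 22, PPTS (10 mol %), 4 Å molecular sieves, PhMe, 45 °C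
Reagents that add atoms: none
Why: Chiral phosphoric acid-catalysed allylboration through a closed chair transition state: the E geometry of 20 puts the CH2CO2Me group equatorial and gives the anti adduct (hence the cis lactone), while the catalyst, bound to a boronate oxygen and the formyl hydrogen, should direct attack to the Re face of the enal, so that C2 and C1 are set together before mild acid closes the γ-lactone.

**Step 15**
Reactants: 23 (4R,5R)-4-ethenyl-5-[(1E,5Z,9E)-10-iodo-2-methyl-6-{[tert-butyl(dimethyl)silyl]oxymethyl}undeca-1,5,9-trien-1-yl]oxolan-2-one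
Product: 25 (1S,2R,3E,7Z,11E)-19-[tert-butyl(dimethyl)silyl]oxycembra-3,7,11-trien-16,2-olide, via alkylborane 24 (not isolated)
Conditions: 9-BBN (2.2 equiv), THF, 0 °C to rt; H2O; then 12 h addition to Pd(dppf)Cl2 (20 mol %), AsPh3 (40 mol %), Cs2CO3 (5 equiv), DMF/THF/H2O, 50 °C, 1 mM; pH 4 work-up
Reagents that add atoms: 9-borabicyclo[3.3.1]nonane, B1C2CCCC1CCC2 (boron unit stays only in 24)
Why: 9-BBN adds anti-Markovnikov to the only monosubstituted alkene (C13=C14) and places boron on C13; hydroxide from the aqueous carbonate turns the borane into a borate, zerovalent palladium inserts into the C12–I bond with retention of the E geometry, the primary alkyl group passes from boron to palladium and reductive elimination forms C12–C13. The closest known reaction type is the intramolecular B-alkyl Suzuki–Miyaura macrocyclisation of an (E)-2-iodo-2-alkene with a tethered alkyl-9-BBN, established for terpenoid carbocycles of twelve and more members. The 14-membered ring is closed at an sp2–sp3 bond by reductive elimination from a 15-membered alkyl(alkenyl)palladacycle, which leaves the C11=C12 double bond inside the new ring and the lactone untouched. No stereocentre is formed: C1 and C2 are remote from the reacting carbons and not epimerisable under carbonate, and the C11=C12 geometry is that of iodide 23. The step needs chemoselective hydroboration (secured by the steric preference of 9-BBN for the lone vinyl group over three trisubstituted alkenes and the lactone carbonyl), cyclisation over oligomerisation (secured by slow addition at about 1 mM and by the cis arrangement of the two lactone substituents, which holds both chain ends on one face) and oxidative addition at the alkenyl iodide in preference to ionisation of the allylic C2–O bond (secured by the far higher reactivity of the C–I bond and the hindered trisubstituted allyl system).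

**Step 16**
Reactants: 25 (1S,2R,3E,7Z,11E)-19-[tert-butyl(dimethyl)silyl]oxycembra-3,7,11-trien-16,2-olide
Product: 28 (1S,2S,3E,7Z,11E)-19-[tert-butyl(dimethyl)silyl]oxycembra-3,7,11,15(17)-tetraen-16,2-olide, via Mannich base 26 (not isolated), via ammonium iodide 27 (not isolated)
Conditions: LiN(i-Pr)2, THF, −78 °C; CH2=NMe2+ I−, −78 °C to rt; crude 26, MeI, MeOH, rt; crude 27, aq. NaHCO3/CH2Cl2, rt
Reagents that add atoms: Eschenmoser's salt, C=[N+](C)C.[I-]; iodomethane, CI (methyl stays only in 27)
Why: Enolate Mannich reaction at C15, N-methylation and base-induced Hofmann-type elimination of trimethylamine install the exocyclic methylene; C1 and C2 are not enolisable and stay unchanged.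

**Step 17**
Reactants: 28 (1S,2S,3E,7Z,11E)-19-[tert-butyl(dimethyl)silyl]oxycembra-3,7,11,15(17)-tetraen-16,2-olide
Product: 29 (1S,2S,3E,7Z,11E)-19-hydroxycembra-3,7,11,15(17)-tetraen-16,2-olide
Conditions: HF·pyridine, pyridine, THF, 0 °C to rt
Reagents that add atoms: none
Why: Fluoride-mediated desilylation under buffered acidic conditions should free the primary alcohol without conjugate addition to the α-methylene lactone.

**Step 18**
Reactants: 29 (1S,2S,3E,7Z,11E)-19-hydroxycembra-3,7,11,15(17)-tetraen-16,2-olide
Product: 30 (1S,2S,3E,7Z,11E)-19-acetoxycembra-3,7,11,15(17)-tetraen-16,2-olide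
Conditions: Ac2O, pyridine, DMAP (cat.), CH2Cl2, 0 °C
Reagents that add atoms: acetic anhydride, CC(=O)OC(C)=O
Why: DMAP-catalysed O-acetylation of the primary allylic alcohol should complete the target without affecting the lactone.

**Compound list**

1 | pent-3-yn-1-ol | CC#CCCO | starting material
2 | (E)-alkenylzirconocene chloride from 1, zirconium on C4 and on oxygen | C/C(=C\CCO[Zr](Cl)(C1C=CC=C1)C1C=CC=C1)[Zr](Cl)(C1C=CC=C1)C1C=CC=C1 | intermediate
3 | (3E)-4-iodopent-3-en-1-ol | C/C(I)=C\CCO | intermediate
4 | (2E)-2,5-diiodopent-2-ene | C/C(I)=C\CCI | intermediate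
5 | methyl 2-[bis(2,2,2-trifluoroethoxy)phosphoryl]acetate | COC(=O)CP(=O)(OCC(F)(F)F)OCC(F)(F)F | starting material
6 | methyl (5E)-2-[bis(2,2,2-trifluoroethoxy)phosphoryl]-6-iodohept-5-enoate (racemic) | COC(=O)C(CC/C=C(\C)I)P(=O)(OCC(F)(F)F)OCC(F)(F)F | intermediate
7 | geraniol, (2E)-3,7-dimethylocta-2,6-dien-1-ol | OC/C=C(\C)CCC=C(C)C | starting material
8 | geranyl 4-methoxybenzyl ether | COc1ccc(COC/C=C(\C)CCC=C(C)C)cc1 | intermediate
9 | 6,7-epoxide of 8 (racemic) | COc1ccc(COC/C=C(\C)CCC2OC2(C)C)cc1 | intermediate
10 | (4E)-6-[(4-methoxyphenyl)methoxy]-4-methylhex-4-enal | COc1ccc(COC/C=C(\C)CCC=O)cc1 | intermediate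
11 | methyl (2Z,6E)-2-[(3E)-4-iodopent-3-en-1-yl]-8-[(4-methoxyphenyl)methoxy]-6-methylocta-2,6-dienoate | COc1ccc(COC/C=C(\C)CC/C=C(\C(=O)OC)CC/C=C(\C)I)cc1 | intermediate
12 | (2Z,6E)-2-[(3E)-4-iodopent-3-en-1-yl]-8-[(4-methoxyphenyl)methoxy]-6-methylocta-2,6-dien-1-ol | COc1ccc(COC/C=C(\C)CC/C=C(\CO)CC/C=C(\C)I)cc1 | intermediate
13 | tert-butyldimethylsilyl ether of 12 | COc1ccc(COC/C=C(\C)CC/C=C(\CO[Si](C)(C)C(C)(C)C)CC/C=C(\C)I)cc1 | intermediate
14 | (2E,6Z,10E)-7-{[tert-butyl(dimethyl)silyl]oxymethyl}-11-iodo-3-methyldodeca-2,6,10-trien-1-ol | OC/C=C(\C)CC/C=C(\CO[Si](C)(C)C(C)(C)C)CC/C=C(\C)I | intermediate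
15 | (2E,6Z,10E)-7-{[tert-butyl(dimethyl)silyl]oxymethyl}-11-iodo-3-methyldodeca-2,6,10-trienal | O=C/C=C(\C)CC/C=C(\CO[Si](C)(C)C(C)(C)C)CC/C=C(\C)I | intermediate
16 | methyl acetate | COC(C)=O | starting material
17 | acrolein | C=CC=O | starting material
18 | methyl 3-hydroxypent-4-enoate (racemic) | COC(=O)CC(O)C=C | intermediate
19 | methyl 3-[(methoxycarbonyl)oxy]pent-4-enoate (racemic) | COC(=O)CC(OC(=O)OC)C=C | intermediate
20 | methyl (3E)-5-(4,4,5,5-tetramethyl-1,3,2-dioxaborolan-2-yl)pent-3-enoate | COC(=O)C/C=C/CB1OC(C)(C)C(C)(C)O1 | intermediate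
21 | O-(pinacolatoboryl) derivative of 22 | COC(=O)C[C@H](C=C)[C@@H](OB1OC(C)(C)C(C)(C)O1)/C=C(\C)CC/C=C(\CO[Si](C)(C)C(C)(C)C)CC/C=C(\C)I | intermediate
22 | methyl (3R,4R,5E,9Z,13E)-3-ethenyl-4-hydroxy-14-iodo-6-methyl-10-{[tert-butyl(dimethyl)silyl]oxymethyl}pentadeca-5,9,13-trienoate | COC(=O)C[C@H](C=C)[C@@H](O)/C=C(\C)CC/C=C(\CO[Si](C)(C)C(C)(C)C)CC/C=C(\C)I | intermediate
23 | (4R,5R)-4-ethenyl-5-[(1E,5Z,9E)-10-iodo-2-methyl-6-{[tert-butyl(dimethyl)silyl]oxymethyl}undeca-1,5,9-trien-1-yl]oxolan-2-one (cis) | O=C1O[C@@H](/C=C(\C)CC/C=C(\CO[Si](C)(C)C(C)(C)C)CC/C=C(\C)I)[C@@H](C=C)C1 | intermediate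
24 | 23 with CH2CH2(9-borabicyclo[3.3.1]nonan-9-yl) in place of the vinyl group | O=C1O[C@@H](/C=C(\C)CC/C=C(\CO[Si](C)(C)C(C)(C)C)CC/C=C(\C)I)[C@@H](CCB2C3CCCC2CCC3)C1 | intermediate
25 | (1S,2R,3E,7Z,11E)-19-[tert-butyl(dimethyl)silyl]oxycembra-3,7,11-trien-16,2-olide (cis-fused lactone on the 14-membered ring) | C1C(=O)O[C@H]2/C=C(\C)CC/C=C(\CO[Si](C)(C)C(C)(C)C)CC/C=C(\C)CC[C@@H]12 | intermediate
26 | 15-[(dimethylamino)methyl] derivative of 25 (C15 epimers) | CN(C)CC1C(=O)O[C@H]2/C=C(\C)CC/C=C(\CO[Si](C)(C)C(C)(C)C)CC/C=C(\C)CC[C@@H]12 | intermediate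
27 | N-methyl ammonium iodide of 26 | C[N+](C)(C)CC1C(=O)O[C@H]2/C=C(\C)CC/C=C(\CO[Si](C)(C)C(C)(C)C)CC/C=C(\C)CC[C@@H]12.[I-] | intermediate
28 | (1S,2S,3E,7Z,11E)-19-[tert-butyl(dimethyl)silyl]oxycembra-3,7,11,15(17)-tetraen-16,2-olide | C=C1C(=O)O[C@H]2/C=C(\C)CC/C=C(\CO[Si](C)(C)C(C)(C)C)CC/C=C(\C)CC[C@@H]12 | intermediate
29 | (1S,2S,3E,7Z,11E)-19-hydroxycembra-3,7,11,15(17)-tetraen-16,2-olide | C=C1C(=O)O[C@H]2/C=C(\C)CC/C=C(\CO)CC/C=C(\C)CC[C@@H]12 | intermediate
30 | (1S,2S,3E,7Z,11E)-19-acetoxycembra-3,7,11,15(17)-tetraen-16,2-olide (C7=C8 is Z by the sequence rule, ring bonds trans) | C=C1C(=O)O[C@H]2/C=C(\C)CC/C=C(\COC(C)=O)CC/C=C(\C)CC[C@@H]12 | target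

**Step count**

Total steps: 18. Longest linear sequence: 13 (steps 1–3, 6–10, 14–18).

**Steps most likely to fail**

Step 15 (ring closure). What may go wrong: intermolecular coupling to oligomers, loss of boron by protodeboronation or β-hydride elimination from the alkylpalladium, base-induced opening of the lactone, or ionisation of the allylic C2–O bond by zerovalent palladium. The fallback sets out from 23 and comes back at 25, and it replaces the borate by an isolated, base-free zinc nucleophile. Hydroboration–oxidation of the vinyl group (9-BBN, then NaBO3·4H2O) should give the primary alcohol F1. Appel iodination (I2, PPh3, imidazole) should give the primary iodide F2. Zinc dust with LiCl in THF at 30 °C should insert only into the sp3 C–I bond to give the alkylzinc iodide F3. Slow addition of F3 to Pd(PPh3)4 in THF at high dilution should close C12–C13 by intramolecular Negishi coupling to 25.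

Step 14 (allylboration). What may go wrong: poor facial selectivity of the catalyst with a β,β-disubstituted enal and a functionalised boronate, or slow addition that lets the uncatalysed racemic pathway compete. The fallback sets out from 15 and comes back at 22, and it moves stereocontrol from a catalyst to the ligands on boron. Johnson–Claisen rearrangement of propargyl alcohol with trimethyl orthoacetate (propionic acid cat., 110 °C) should give methyl penta-3,4-dienoate F4. Hydroboration of its terminal allene carbon with (+)-diisopinocampheylborane (from (−)-α-pinene), followed by brief warming to equilibrate to the E isomer, should give the (E)-allyl(diisopinocampheyl)borane F5. Addition of F5 to 15 at −78 °C through the same chair transition state, now with Re-face control by the terpene ligands, should give the borinate F6. Work-up with NaBO3·4H2O should release 22, which lactonises to 23 as in step 14.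

Step 3 (phosphonate alkylation). What may go wrong: the fluorinated phosphonate anion is a weak nucleophile, so dialkylation and E2 elimination of the homoallylic iodide can overtake the slow substitution. The fallback sets out from 4 and comes back at 6, and it alkylates first and introduces the trifluoroethyl esters afterwards. Alkylation of the more nucleophilic trimethyl phosphonoacetate (COC(=O)CP(=O)(OC)OC; NaH, DMF) with 4 should give the dimethyl phosphonate F7. Bromotrimethylsilane in CH2Cl2 should cleave only the phosphonate methyl esters to give the bis(trimethylsilyl) phosphonate F8. Oxalyl chloride with catalytic DMF should give the phosphonic dichloride F9. 2,2,2-Trifluoroethanol and Et3N should then give 6.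

**Further compounds**

F1 | step 15 | 23 with CH2CH2OH in place of the vinyl group | O=C1O[C@@H](/C=C(\C)CC/C=C(\CO[Si](C)(C)C(C)(C)C)CC/C=C(\C)I)[C@@H](CCO)C1
F2 | step 15 | 23 with CH2CH2I in place of the vinyl group | O=C1O[C@@H](/C=C(\C)CC/C=C(\CO[Si](C)(C)C(C)(C)C)CC/C=C(\C)I)[C@@H](CCI)C1
F3 | step 15 | alkylzinc iodide from F2 | O=C1O[C@@H](/C=C(\C)CC/C=C(\CO[Si](C)(C)C(C)(C)C)CC/C=C(\C)I)[C@@H](CC[Zn]I)C1
F4 | step 14 | methyl penta-3,4-dienoate | COC(=O)CC=C=C
F5 | step 14 | methyl (3E)-5-[bis(isopinocampheyl)boranyl]pent-3-enoate, isopinocampheyl groups from (−)-α-pinene | COC(=O)C/C=C/CB([C@H]1C[C@H]2C[C@@H]([C@@H]1C)C2(C)C)[C@H]1C[C@H]2C[C@@H]([C@@H]1C)C2(C)C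
F6 | step 14 | O-[bis(isopinocampheyl)boranyl] derivative of 22 | COC(=O)C[C@H](C=C)[C@@H](OB([C@H]1C[C@H]2C[C@@H]([C@@H]1C)C2(C)C)[C@H]1C[C@H]2C[C@@H]([C@@H]1C)C2(C)C)/C=C(\C)CC/C=C(\CO[Si](C)(C)C(C)(C)C)CC/C=C(\C)I
F7 | step 3 | methyl (5E)-2-(dimethoxyphosphoryl)-6-iodohept-5-enoate (racemic) | COC(=O)C(CC/C=C(\C)I)P(=O)(OC)OC
F8 | step 3 | methyl (5E)-2-[bis(trimethylsilyloxy)phosphoryl]-6-iodohept-5-enoate (racemic) | COC(=O)C(CC/C=C(\C)I)P(=O)(O[Si](C)(C)C)O[Si](C)(C)C
F9 | step 3 | methyl (5E)-2-(dichlorophosphoryl)-6-iodohept-5-enoate (racemic) | COC(=O)C(CC/C=C(\C)I)P(=O)(Cl)Cl
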